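## Analysis of the target

CNP0188003.0 is a linear pentamer of acylphloroglucinol units: five six-membered carbocycles (rings A to E) joined head to tail by four CH2 bridges. Rings A and E are dearomatised 2-butanoyl-4,4-dimethylcyclohexane-1,3,5-trione units, drawn as dienols. Rings B, C and D are butanoyl-2,4,6-trihydroxybenzenes whose two remaining ring carbons carry the bridges. There is no stereocentre and no double-bond geometry, and a mirror plane runs through ring C, so B/D and A/E are pairwise equivalent and the problem is one of constitution only. The sensitive groups are nine phenols, four vinylogous acids and the diarylmethane bridges, which change partners under acid or base once the rings are free polyphenols. The difficulty lies in rings B and D: each is hexasubstituted and unsymmetrical, with one bridge to ring C and one to an end ring, so condensation of phenols with a one-carbon electrophile gives statistical mixtures. In ring B (b1 bonded to the ring A bridge, b3 to the ring C bridge) oxygen sits on b2, b4 and b6 and butanoyl on b5. The run b4–b5–b6–b1 with its substituents is C6–C5–C4–C3 of a 5-acyl-4,6-dialkoxy-2-pyrone, and b3–b2 is the carbon pair of an oxygenated alkyne; the strategy rests on this.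

## Retrosynthetic reasoning

**27 to 26.** The nine aryl O–alkyl bonds (seven methyl, two ethyl) are cut last. The phenols stay masked throughout because free phloroglucinol rings make the bridges labile. The forward step is one exhaustive ether cleavage with a boron halide.

**26 to 21 and 24.** The two outer bridges are cut between the CH2 carbon and the end ring. The end ring 24 has a single nucleophilic ring carbon, so it can only react once. The bridge carbon stays on rings B and D as a methoxymethyl group, which ionises to a 2,4,6-trialkoxybenzyl cation. Cutting on the other side of the CH2 would require a free ring B carbon and a shared one-carbon electrophile, which is the source of mixtures. The gain is that both end rings enter in one step; 24 comes in one step from 22 by double C-methylation.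

**21 to 9 and 17 (key disconnection).** In each of rings B and D the bonds b3–b4 and b1–b2 are cut. This removes b4, b5, b6 and b1 with butanoyl, two oxygens and the bridge handle as pyrone 17, whose C2 with the ring oxygen leaves as gas in the forward sense. It leaves b3 and b2 as the alkyne carbons of an ynol ether arm on ring C, as in 9. No other cut delivers a hexasubstituted ring with all six substituents placed by the polarity of the two partners. The forward reaction has to add two pyrones to two adjacent arms and expel the lactone bridge twice.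

**9 to 5 and 6, then 5 to 3 to 1 and 2.** The propargylic CH2–C(sp) bonds are cut to a bis(benzylic chloride) and the acetylide of 6. The acetylide is used as its zinc derivative 8 because the butanoyl ketone of 5 would not survive a lithium acetylide. The chloromethyl groups go back to the two free ring carbons of 3, and the butanoyl group to Friedel–Crafts acylation of 1 with 2.

**17 to 16 to 15.** The C5–acyl bond of the pyrone is cut. The butanoyl group must come after ring closure: with the ketone in place, its oxygen and not the ester oxygen would capture the activated acid and give the isomeric pyrone in which the ketone oxygen is the ring oxygen. C5 is the only ring CH of 15 and is the β-carbon of its ketene acetal unit, so it is iodinated cleanly, and the iodide is carbonylated with a propyl–zinc reagent.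

**15 to 13 to 11 to 10.** The lactone O1–C2 bond is cut to the half ester 13, in which the methyl ester is cis to the acid-bearing chain and supplies the ring oxygen and the 6-methoxy group. The carboxyl carbon C2 is cut from the γ-carbon of enol ether 11, which is the O-methylated form of the commercial β-keto ester 10. This fixes the 4-methoxy group and the methoxymethyl group before the ring exists and leaves no regiochemical choice in the ring closure.

## Alternatives that were turned down

**Alternative 1:** The disconnection is on ring C only: the bond from the ring to the butanoyl carbonyl and the adjacent C–OH bond are cut, which leads back to an aryne. The precursor is the ortho-silyl aryl triflate A1, a B–C–D trimer whose ring C carries trimethylsilyl and triflate on neighbouring carbons. In the forward step fluoride generates the aryne, the carboxylate oxygen of butanoic acid A2 adds to the aryne carbon remote from the methoxy group, and the aryl anion takes the acyl group to give the ortho-hydroxyaryl ketone A3. In its favour, insertion of arynes into the C–O bond of carboxylic acids is a known reaction type and the flanking methoxy group steers the regiochemistry, so on precedent this step is stronger than the pyrone cycloaddition. Against it, the step closes no ring and makes no bridge. The whole B–C–D skeleton must already exist, built by Friedel–Crafts benzylations, and A1 demands silyl and triflate on the most crowded ring of a trimer. Protonation of the aryl anion by A2 diverts material to the aryl ester. Rings B and D of A3 still have an unsubstituted carbon, so the outer bridges would have to be made later on partly free phenols, and ring C ends with mixed OH and OMe groups. The chosen route uses its uncertain step to build two rings with all six substituents and the outer bridge carbons in place, and reaches that point in fewer steps.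

**Alternative 2:** Rings A and E are cut between the butanoyl-bearing carbon and the enol carbon next to the CMe2 group, which opens each end ring to a polyketo ester chain as in A4. In the forward step a base enolises the 1,3-diketone methylene of each chain, which attacks the methyl ester beside CMe2 (Dieckmann-type Claisen condensation) and gives the nonamethyl ether A5. In its favour, Claisen closure of such chains to 2-acylcyclohexane-1,3,5-triones is well established, no aromatic regiochemistry is involved, and A5 is one deprotection from the target, as 26 is. On precedent for the key step it is the stronger plan. Against it, A4 needs two ten-carbon polycarbonyl chains attached to rings B and D. Such chains also close by aldol reaction or to pyranones, and the non-enolisable β-keto ester beside CMe2 is open to retro-Claisen cleavage by the alkoxide. The plan also builds the two rings that are cheapest to obtain (24 is one step from 22) and leaves the hexasubstituted rings B and D, with benzylic handles, to be solved anyway. The chosen route puts the ring-forming step where the structure is hard and attaches the end rings ready-made.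

**Alternative 3:** Rings B and D are cut between the ethoxy-bearing carbon and the unsubstituted ring carbon and between the butanoyl-bearing carbon and a hydroxyl-bearing carbon. This gives the bis(diene) A6, in which ring C carries two 1,1,3-tris(trimethylsilyloxy)diene arms, and the acyl ynol ether A7. In the forward step the CH2 terminus of each diene adds to the ethoxy-bearing carbon of A7, the ketene acetal carbon bonds to the acyl-bearing carbon, and loss of silanol aromatises the adduct to A8. In its favour, an electron-rich silyloxydiene with an electron-poor alkynone is a matched, normal-demand pairing with much precedent, whereas the chosen pyrone carries two donor oxygens and meets a donor alkyne. A6 also follows from 5 by alkylation with acetoacetate units. On intrinsic reactivity and precedent this alternative is the stronger one. Against it, A6 is the triply silylated form of a 2-substituted acetoacetic acid, prone to decarboxylation and protodesilylation, and two such arms must survive side by side. A7 is a very electrophilic, moisture-sensitive alkyne. A8 has a free ring carbon and two free hydroxyls on each outer ring, so the bridges to 24 must be made afterwards with a one-carbon linker on a polyphenol, where self-coupling of 24 and over-reaction are expected, and ring C is still a trimethyl ether. The chosen route accepts a harder cycloaddition but delivers rings B and D fully substituted, with the outer bridge carbon in place as a differentiated handle and every phenol masked until the last step.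

Key step: step 9

Remark: 6 (as a hexane solution), 10, 22 and propylzinc bromide are taken as commercial.
Remark: 13, 14, 18 and 20 have stereocentres but are racemic, and all these centres are lost before 21; the end rings are drawn in the enol form of the target SMILES.

## Steps

Step 1
Reactants: 1 1,3,5-trimethoxybenzene; 2 butanoyl chloride
Product: 3 1-(2,4,6-trimethoxyphenyl)butan-1-one
Conditions: AlCl3 (1.1 equiv), CH2Cl2, 0 °C, short reaction time
Reagents that add atoms: none
Why: Friedel–Crafts acylation of a strongly activated arene; the first acyl group deactivates the ring against a second, and the low temperature avoids cleavage of the methoxy groups next to the new ketone.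

Step 2
Reactants: 3 1-(2,4,6-trimethoxyphenyl)butan-1-one
Product: 5 1-[3,5-bis(chloromethyl)-2,4,6-trimethoxyphenyl]butan-1-one, via mono(chloromethyl) ketone 4 (not isolated)
Conditions: (CH2O)n (8 equiv), HCl (g), 1,4-dioxane–conc. HCl, 45 °C; crude product used at once
Reagents that add atoms: formaldehyde (as paraformaldehyde), C=O; hydrogen chloride, Cl
Why: Blanc chloromethylation; each free ring carbon of 3 is ortho to two methoxy groups and para to the third, and the twisted ketone deactivates little. The product has no free ring carbon left, so it cannot be benzylated further, and the excess of reagent suppresses diarylmethane formation from 4.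

Step 3
Reactants: 5 1-[3,5-bis(chloromethyl)-2,4,6-trimethoxyphenyl]butan-1-one; 6 ethoxyethyne
Product: 9 1-[3,5-bis(3-ethoxyprop-2-yn-1-yl)-2,4,6-trimethoxyphenyl]butan-1-one, via lithium ethoxyacetylide 7 (not isolated), via (ethoxyethynyl)zinc chloride 8 (not isolated)
Conditions: 6 (3 equiv), n-BuLi, THF, −78 °C; ZnCl2, −78 → 0 °C; then 5, PdCl2[O(C6H4PPh2)2] (5 mol %), THF, 0 °C → rt; chromatography on Et3N-treated silica
Reagents that add atoms: none
Why: Negishi coupling of an alkynylzinc with a benzylic halide; the zinc acetylide spares the butanoyl ketone and is too weakly basic to isomerise the propargylic arene to an allene. If the benzylic chloride ionises instead, attack at the zinc-bearing carbon gives the same product.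

Step 4
Reactants: 10 methyl 5-methoxy-3-oxopentanoate
Product: 11 methyl (2E)-3,5-dimethoxypent-2-enoate
Conditions: HC(OMe)3 (1.5 equiv), MeOH, H2SO4 (cat.), rt; then distillation
Reagents that add atoms: trimethyl orthoformate, COC(OC)OC
Why: Acid-catalysed ketalisation and loss of methanol to the conjugated enol ether; the E isomer, with the ester cis to the chain, is the thermodynamic product as for 3-methoxybut-2-enoates. Methanol as solvent holds back β-elimination of the 5-methoxy group.

Step 5
Reactants: 11 methyl (2E)-3,5-dimethoxypent-2-enoate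
Product: 13 (3E)-3,5-dimethoxy-2-(methoxymethyl)-5-oxopent-3-enoic acid (racemic), via lithium dienolate 12 (not isolated)
Conditions: LiN(iPr)2 (1.1 equiv), THF, −78 °C; cannulated into CO2-saturated THF, −78 °C; 1 M HCl to pH 3, 0 °C
Reagents that add atoms: carbon dioxide, O=C=O
Why: γ-Deprotonation of a β-alkoxy enoate and γ-carboxylation of the extended enolate, as in the carboxylation of β-keto ester dianions. The low temperature and inverse quench keep the dienolate from eliminating methoxide.

Step 6
Reactants: 13 (3E)-3,5-dimethoxy-2-(methoxymethyl)-5-oxopent-3-enoic acid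
Product: 15 4,6-dimethoxy-3-(methoxymethyl)-2H-pyran-2-one, via acid chloride 14 (not isolated)
Conditions: (COCl)2 (1.2 equiv), DMF (cat.), CH2Cl2, 0 °C; then Et3N (2.5 equiv), 0 °C → rt
Reagents that add atoms: none
Why: Classical closure of a glutaconic half ester to a 6-alkoxy-2-pyrone: the carbonyl oxygen of the cis ester attacks the acid chloride (or the derived vinylketene closes by oxa-6π electrocyclisation) and HCl is lost. No ketone is present, so only the ester oxygen can close the ring; the stereocentre of 13 becomes sp2.

Step 7
Reactants: 15 4,6-dimethoxy-3-(methoxymethyl)-2H-pyran-2-one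
Product: 16 5-iodo-4,6-dimethoxy-3-(methoxymethyl)-2H-pyran-2-one
Conditions: N-iodosuccinimide (1.1 equiv), MeCN, 0 °C → rt, dark
Reagents that add atoms: N-iodosuccinimide, O=C1CCC(=O)N1I
Why: Electrophilic halogenation of an electron-rich 2-pyrone; C5 is the only ring CH and the β-carbon of the C6 ketene acetal unit. The neutral conditions leave the methoxymethyl group untouched.

Step 8
Reactants: 16 5-iodo-4,6-dimethoxy-3-(methoxymethyl)-2H-pyran-2-one
Product: 17 5-butanoyl-4,6-dimethoxy-3-(methoxymethyl)-2H-pyran-2-one
Conditions: CO (1 atm), PrZnBr (1.5 equiv), Pd(PPh3)4 (5 mol %), THF, rt → 40 °C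
Reagents that add atoms: carbon monoxide, [C-]#[O+]; propylzinc bromide, CCC[Zn]Br
Why: Carbonylative Negishi coupling: oxidative addition at the alkenyl iodide, CO insertion, propyl transfer from zinc and reductive elimination give the ketone. The organozinc does not attack the lactone, and the electron-rich iodide favours CO insertion over direct propyl coupling.

Step 9
Reactants: 9 1-[3,5-bis(3-ethoxyprop-2-yn-1-yl)-2,4,6-trimethoxyphenyl]butan-1-one; 17 5-butanoyl-4,6-dimethoxy-3-(methoxymethyl)-2H-pyran-2-one
Product: 21 1-{3,5-bis[[3-butanoyl-6-ethoxy-2,4-dimethoxy-5-(methoxymethyl)phenyl]methyl]-2,4,6-trimethoxyphenyl}butan-1-one, via first bridged lactone 18 (not isolated), via mono-annulated ynol ether 19 (not isolated), via second bridged lactone 20 (not isolated)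
Conditions: 17 (2.6 equiv), PhMe (1.0 M), 4 Å MS, 80 °C, sealed tube, Ar
Reagents that add atoms: none
Why: Proposed new method: the CH2-bearing carbon of each ynol ether arm of 9, the nucleophilic end of the C≡C–OEt unit, attacks C6 of 17, which is the β-carbon of the C5 butanoyl enone and the terminus of the dienoate; the resulting zwitterion (ketene-oxonium cation, anion spread over C5, C3 and both carbonyls) closes from C3 to the ethoxy-bearing carbon, so the event is an asynchronous inverse-electron-demand [4+2] cycloaddition. The bridged lactones 18 and 20 (2-oxabicyclo[2.2.2]octa-5,7-dien-3-ones) then lose CO2 by retro-[4+2] at the reaction temperature, which makes the sequence irreversible and leaves the benzene ring. The closest known reaction type is the inverse-demand Diels–Alder reaction of acceptor-substituted 2-pyrones (3-acyl, 3- or 5-alkoxycarbonyl) with ketene acetals, ynamines or ynol ethers followed by CO2 extrusion; it has not been shown for a 5-acyl-4,6-dialkoxy-2-pyrone, whose donor oxygens lower its electrophilicity, nor twice on neighbouring arms of one arene. Rings B and D are each closed by intermolecular [4+2] cycloaddition between C3 and C6 of one molecule of 17 and one alkyne arm, followed by cycloreversion, and not by cyclisation of a chain. No stereocentre is formed in 21; the bridgehead centres of 18 and 20 are racemic and vanish on aromatisation. The step needs regioselectivity (CH2-bearing carbon to C6, ethoxy-bearing carbon to C3), which the matched polarity of the ynol ether and the acyl-activated ketene acetal carbon C6 should secure, and periselectivity (closure at C3 and not at C5 or the butanoyl oxygen), which is helped by the fact that only the C3 adduct can lose CO2 while the other adducts are strained ketene acetals that can revert. The temperature is held at 80 °C so that the ynol ethers do not lose ethylene by retro-ene reaction, and the sieves keep out the water and acid that would hydrate them.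

Step 10
Reactants: 22 1-(2,4,6-trihydroxyphenyl)butan-1-one
Product: 24 2-butanoyl-3,5-dihydroxy-4,4-dimethylcyclohexa-2,5-dien-1-one, via C-methyl phlorobutyrophenone 23 (not isolated)
Conditions: NaOMe (3 equiv), MeI (2.2 equiv), MeOH, 0 °C → rt; chromatography
Reagents that add atoms: iodomethane, CI
Why: Base-mediated dearomatising C-methylation of an acylphloroglucinol, a known route to acylfilicinic acids; the geminal dimethyl product should be separable from mono- and over-methylated material.

Step 11
Reactants: 21 1-{3,5-bis[[3-butanoyl-6-ethoxy-2,4-dimethoxy-5-(methoxymethyl)phenyl]methyl]-2,4,6-trimethoxyphenyl}butan-1-one; 24 2-butanoyl-3,5-dihydroxy-4,4-dimethylcyclohexa-2,5-dien-1-one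
Product: 26 1-{3,5-bis[(3-butanoyl-6-ethoxy-2,4-dimethoxy-5-{[5-butanoyl-2,4-dihydroxy-3,3-dimethyl-6-oxocyclohexa-1,4-dien-1-yl]methyl}phenyl)methyl]-2,4,6-trimethoxyphenyl}butan-1-one, via mono-alkylated trimer 25 (not isolated)
Conditions: 24 (2.4 equiv), BF3·OEt2 (3 equiv), CH2Cl2, −40 → 0 °C
Reagents that add atoms: none
Why: Lewis acid ionisation of each benzylic methyl ether gives a 2,4,6-trialkoxybenzyl cation that alkylates the only free ring carbon of 24 (Friedel–Crafts-type C-benzylation of a cyclic β-triketone). Any O-alkylated material should re-ionise under the same conditions and end on carbon.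

Step 12
Reactants: 26 1-{3,5-bis[(3-butanoyl-6-ethoxy-2,4-dimethoxy-5-{[5-butanoyl-2,4-dihydroxy-3,3-dimethyl-6-oxocyclohexa-1,4-dien-1-yl]methyl}phenyl)methyl]-2,4,6-trimethoxyphenyl}butan-1-one
Product: 27 CNP0188003.0, 1-{3,5-bis[(3-butanoyl-5-{[5-butanoyl-2,4-dihydroxy-3,3-dimethyl-6-oxocyclohexa-1,4-dien-1-yl]methyl}-2,4,6-trihydroxyphenyl)methyl]-2,4,6-trihydroxyphenyl}butan-1-one
Conditions: BBr3 (20 equiv), CH2Cl2, −78 °C → rt; then ice–water, degassed work-up
Reagents that add atoms: none
Why: Exhaustive cleavage of aryl methyl and ethyl ethers by BBr3; the six ethers beside the ketones go first through chelation and the three para ethers follow at room temperature. The aryloxyboron intermediates are less electron-rich than free phenols, which should protect the bridges until hydrolysis.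

## Compound list

1 | 1,3,5-trimethoxybenzene | COc1cc(OC)cc(OC)c1 | starting material
2 | butanoyl chloride | CCCC(=O)Cl | starting material
3 | 1-(2,4,6-trimethoxyphenyl)butan-1-one | CCCC(=O)c1c(OC)cc(OC)cc1OC | intermediate
4 | 1-[3-(chloromethyl)-2,4,6-trimethoxyphenyl]butan-1-one | CCCC(=O)c1c(OC)cc(OC)c(CCl)c1OC | intermediate (not isolated)
5 | 1-[3,5-bis(chloromethyl)-2,4,6-trimethoxyphenyl]butan-1-one | CCCC(=O)c1c(OC)c(CCl)c(OC)c(CCl)c1OC | intermediate
6 | ethoxyethyne (ethoxyacetylene) | CCOC#C | starting material
7 | lithium ethoxyacetylide | CCOC#C[Li] | intermediate (not isolated)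
8 | (ethoxyethynyl)zinc chloride | CCOC#C[Zn]Cl | intermediate (not isolated)
9 | 1-[3,5-bis(3-ethoxyprop-2-yn-1-yl)-2,4,6-trimethoxyphenyl]butan-1-one (ring C core) | CCCC(=O)c1c(OC)c(CC#COCC)c(OC)c(CC#COCC)c1OC | intermediate
10 | methyl 5-methoxy-3-oxopentanoate | COCCC(=O)CC(=O)OC | starting material
11 | methyl (2E)-3,5-dimethoxypent-2-enoate | COCC/C(OC)=C\C(=O)OC | intermediate
12 | lithium 1,3,5-trimethoxypenta-1,3-dien-1-olate (dienolate of 11, one geometry drawn) | COC/C=C(OC)/C=C(/OC)O[Li] | intermediate (not isolated)
13 | (3E)-3,5-dimethoxy-2-(methoxymethyl)-5-oxopent-3-enoic acid (racemic) | COCC(C(=O)O)/C(OC)=C\C(=O)OC | intermediate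
14 | methyl (2E)-5-chloro-3-methoxy-4-(methoxymethyl)-5-oxopent-2-enoate (racemic) | COCC(C(=O)Cl)/C(OC)=C\C(=O)OC | intermediate (not isolated)
15 | 4,6-dimethoxy-3-(methoxymethyl)-2H-pyran-2-one | COCC1=C(OC)C=C(OC)OC1=O | intermediate
16 | 5-iodo-4,6-dimethoxy-3-(methoxymethyl)-2H-pyran-2-one | COCC1=C(OC)C(I)=C(OC)OC1=O | intermediate
17 | 5-butanoyl-4,6-dimethoxy-3-(methoxymethyl)-2H-pyran-2-one | CCCC(=O)C1=C(OC)OC(=O)C(COC)=C1OC | intermediate
18 | 7-butanoyl-6-{[3-butanoyl-5-(3-ethoxyprop-2-yn-1-yl)-2,4,6-trimethoxyphenyl]methyl}-5-ethoxy-1,8-dimethoxy-4-(methoxymethyl)-2-oxabicyclo[2.2.2]octa-5,7-dien-3-one (racemic) | CCCC(=O)c1c(OC)c(CC#COCC)c(OC)c(CC2=C(OCC)C3(COC)C(=O)OC2(OC)C(C(=O)CCC)=C3OC)c1OC | intermediate (not isolated)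
19 | 1-{3-[[3-butanoyl-6-ethoxy-2,4-dimethoxy-5-(methoxymethyl)phenyl]methyl]-5-(3-ethoxyprop-2-yn-1-yl)-2,4,6-trimethoxyphenyl}butan-1-one | CCCC(=O)c1c(OC)c(CC#COCC)c(OC)c(Cc2c(OCC)c(COC)c(OC)c(C(=O)CCC)c2OC)c1OC | intermediate (not isolated)
20 | 7-butanoyl-6-{[3-butanoyl-5-[[3-butanoyl-6-ethoxy-2,4-dimethoxy-5-(methoxymethyl)phenyl]methyl]-2,4,6-trimethoxyphenyl]methyl}-5-ethoxy-1,8-dimethoxy-4-(methoxymethyl)-2-oxabicyclo[2.2.2]octa-5,7-dien-3-one (racemic) | CCCC(=O)c1c(OC)c(CC2=C(OCC)C3(COC)C(=O)OC2(OC)C(C(=O)CCC)=C3OC)c(OC)c(Cc2c(OCC)c(COC)c(OC)c(C(=O)CCC)c2OC)c1OC | intermediate (not isolated)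
21 | 1-{3,5-bis[[3-butanoyl-6-ethoxy-2,4-dimethoxy-5-(methoxymethyl)phenyl]methyl]-2,4,6-trimethoxyphenyl}butan-1-one (B–C–D trimer) | CCCC(=O)c1c(OC)c(Cc2c(OCC)c(COC)c(OC)c(C(=O)CCC)c2OC)c(OC)c(Cc2c(OCC)c(COC)c(OC)c(C(=O)CCC)c2OC)c1OC | intermediate
22 | 1-(2,4,6-trihydroxyphenyl)butan-1-one | CCCC(=O)c1c(O)cc(O)cc1O | starting material
23 | 1-(2,4,6-trihydroxy-3-methylphenyl)butan-1-one | CCCC(=O)c1c(O)cc(O)c(C)c1O | intermediate (not isolated)
24 | 2-butanoyl-3,5-dihydroxy-4,4-dimethylcyclohexa-2,5-dien-1-one (butyrylfilicinic acid) | CCCC(=O)C1=C(O)C(C)(C)C(O)=CC1=O | intermediate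
25 | 1-{3-[(3-butanoyl-6-ethoxy-2,4-dimethoxy-5-{[5-butanoyl-2,4-dihydroxy-3,3-dimethyl-6-oxocyclohexa-1,4-dien-1-yl]methyl}phenyl)methyl]-5-[[3-butanoyl-6-ethoxy-2,4-dimethoxy-5-(methoxymethyl)phenyl]methyl]-2,4,6-trimethoxyphenyl}butan-1-one | CCCC(=O)c1c(OC)c(Cc2c(OCC)c(COC)c(OC)c(C(=O)CCC)c2OC)c(OC)c(Cc2c(OCC)c(CC3=C(O)C(C)(C)C(O)=C(C(=O)CCC)C3=O)c(OC)c(C(=O)CCC)c2OC)c1OC | intermediate (not isolated)
26 | 1-{3,5-bis[(3-butanoyl-6-ethoxy-2,4-dimethoxy-5-{[5-butanoyl-2,4-dihydroxy-3,3-dimethyl-6-oxocyclohexa-1,4-dien-1-yl]methyl}phenyl)methyl]-2,4,6-trimethoxyphenyl}butan-1-one | CCCC(=O)c1c(OC)c(Cc2c(OCC)c(CC3=C(O)C(C)(C)C(O)=C(C(=O)CCC)C3=O)c(OC)c(C(=O)CCC)c2OC)c(OC)c(Cc2c(OCC)c(CC3=C(O)C(C)(C)C(O)=C(C(=O)CCC)C3=O)c(OC)c(C(=O)CCC)c2OC)c1OC | intermediate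
27 | CNP0188003.0, 1-{3,5-bis[(3-butanoyl-5-{[5-butanoyl-2,4-dihydroxy-3,3-dimethyl-6-oxocyclohexa-1,4-dien-1-yl]methyl}-2,4,6-trihydroxyphenyl)methyl]-2,4,6-trihydroxyphenyl}butan-1-one | CCCC(=O)C1=C(O)C(C)(C)C(O)=C(Cc2c(O)c(Cc3c(O)c(Cc4c(O)c(CC5=C(O)C(C)(C)C(O)=C(C(=O)CCC)C5=O)c(O)c(C(=O)CCC)c4O)c(O)c(C(=O)CCC)c3O)c(O)c(C(=O)CCC)c2O)C1=O | target

## Step count and least certain steps

Total step count: 12. Longest linear sequence: 8 steps (10 to 27 through steps 4, 5, 6, 7, 8, 9, 11 and 12).

**Step 9 (key step).** The most likely failure is lack of reaction: the pyrone carries two donor oxygens and the alkyne is itself a donor, so the cycloaddition may need more heat than the ynol ethers tolerate before they lose ethylene to ketenes. The zwitterion may also close at the butanoyl oxygen or at C5 and drain material, and the second annulation next to the first new ring is crowded.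
The fallback uses known chemistry, sets out from 5 and 3 and comes back at 27. Friedel–Crafts benzylation of an excess of 3 with 5 (ZnCl2, CH2Cl2) should give the trimer 1-{3,5-bis[(3-butanoyl-2,4,6-trimethoxyphenyl)methyl]-2,4,6-trimethoxyphenyl}butan-1-one F1. Chloromethylation of the one free carbon on each outer ring, under the conditions of step 2, gives 1-{3,5-bis[[3-butanoyl-5-(chloromethyl)-2,4,6-trimethoxyphenyl]methyl]-2,4,6-trimethoxyphenyl}butan-1-one F2. C-alkylation of 24 with F2 (ZnCl2, CH2Cl2) gives the nonamethyl ether of the target F3, and BBr3 as in step 12 gives 27.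

**Step 3.** The zinc halide may ionise the doubly ortho-alkoxy benzylic chloride before the palladium cycle turns over, which would lead to oligomers or to alkylation of the product ynol ether at carbon; isomerisation of the propargylic arene to an allene is a second risk.
The fallback sets out from 5 and 7 and comes back at 9. The acetylide 7 is quenched with Bu3SnCl to the distillable tributyl(ethoxyethynyl)stannane F4, which is coupled with 5 in a Stille reaction (Pd(PPh3)4, THF, 50 °C) in a medium free of Lewis acid.

**Step 8.** Direct propyl transfer without CO insertion, or reduction of the iodide, would give the wrong C5 substituent.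
The fallback sets out from 16 and comes back at 17. A Nozaki–Hiyama–Kishi addition of 16 to butanal (CrCl2, NiCl2 (cat.), DMF) gives 5-(1-hydroxybutyl)-4,6-dimethoxy-3-(methoxymethyl)-2H-pyran-2-one F5 (racemic), which Dess–Martin periodinane oxidises to 17.

**Step 11.** The Lewis acid may also protonate or ionise at the existing ring C bridges and start bridge exchange, and chelation of 24 by boron may slow the C-alkylation so that this side process gains ground.
The fallback sets out from 21 and comes back at 26. DDQ (CH2Cl2–H2O) oxidises the two benzylic methyl ethers to the dialdehyde 1-{3,5-bis[(3-butanoyl-6-ethoxy-5-formyl-2,4-dimethoxyphenyl)methyl]-2,4,6-trimethoxyphenyl}butan-1-one F6. Reductive Knoevenagel alkylation of 24 with F6 (L-proline (cat.), Hantzsch ester, CH2Cl2) forms the bridges under neutral conditions.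

**Step 12.** The three ethers para to the ketones (the ring C 4-methoxy and the two ethoxy groups) cleave slowly, and the long exposure to BBr3 and HBr that they need may cause bridge scrambling or incomplete deprotection.
The fallback sets out from 26 and comes back at 27. BCl3 (CH2Cl2, −78 → 0 °C) removes only the six chelated methyl ethers and gives the hexaphenol 1-{3,5-bis[(3-butanoyl-6-ethoxy-2,4-dihydroxy-5-{[5-butanoyl-2,4-dihydroxy-3,3-dimethyl-6-oxocyclohexa-1,4-dien-1-yl]methyl}phenyl)methyl]-2,6-dihydroxy-4-methoxyphenyl}butan-1-one F7. The remaining three ethers are then cleaved by AlCl3/EtSH at 0 °C, where the thiol acts as a soft nucleophile.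

## Further compounds

F1 | step 9 | 1-{3,5-bis[(3-butanoyl-2,4,6-trimethoxyphenyl)methyl]-2,4,6-trimethoxyphenyl}butan-1-one | CCCC(=O)c1c(OC)c(Cc2c(OC)cc(OC)c(C(=O)CCC)c2OC)c(OC)c(Cc2c(OC)cc(OC)c(C(=O)CCC)c2OC)c1OC
F2 | step 9 | 1-{3,5-bis[[3-butanoyl-5-(chloromethyl)-2,4,6-trimethoxyphenyl]methyl]-2,4,6-trimethoxyphenyl}butan-1-one | CCCC(=O)c1c(OC)c(Cc2c(OC)c(CCl)c(OC)c(C(=O)CCC)c2OC)c(OC)c(Cc2c(OC)c(CCl)c(OC)c(C(=O)CCC)c2OC)c1OC
F3 | step 9 | nonamethyl ether of 27 (all nine phenolic hydroxyls of rings B, C and D as methyl ethers) | CCCC(=O)c1c(OC)c(Cc2c(OC)c(CC3=C(O)C(C)(C)C(O)=C(C(=O)CCC)C3=O)c(OC)c(C(=O)CCC)c2OC)c(OC)c(Cc2c(OC)c(CC3=C(O)C(C)(C)C(O)=C(C(=O)CCC)C3=O)c(OC)c(C(=O)CCC)c2OC)c1OC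
F4 | step 3 | tributyl(ethoxyethynyl)stannane | CCCC[Sn](CCCC)(CCCC)C#COCC
F5 | step 8 | 5-(1-hydroxybutyl)-4,6-dimethoxy-3-(methoxymethyl)-2H-pyran-2-one (racemic) | CCCC(O)C1=C(OC)OC(=O)C(COC)=C1OC
F6 | step 11 | 1-{3,5-bis[(3-butanoyl-6-ethoxy-5-formyl-2,4-dimethoxyphenyl)methyl]-2,4,6-trimethoxyphenyl}butan-1-one | CCCC(=O)c1c(OC)c(Cc2c(OCC)c(C=O)c(OC)c(C(=O)CCC)c2OC)c(OC)c(Cc2c(OCC)c(C=O)c(OC)c(C(=O)CCC)c2OC)c1OC
F7 | step 12 | 1-{3,5-bis[(3-butanoyl-6-ethoxy-2,4-dihydroxy-5-{[5-butanoyl-2,4-dihydroxy-3,3-dimethyl-6-oxocyclohexa-1,4-dien-1-yl]methyl}phenyl)methyl]-2,6-dihydroxy-4-methoxyphenyl}butan-1-one | CCCC(=O)c1c(O)c(Cc2c(OCC)c(CC3=C(O)C(C)(C)C(O)=C(C(=O)CCC)C3=O)c(O)c(C(=O)CCC)c2O)c(OC)c(Cc2c(OCC)c(CC3=C(O)C(C)(C)C(O)=C(C(=O)CCC)C3=O)c(O)c(C(=O)CCC)c2O)c1O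
A1 | alternative 1 | 4,6-bis[(3-butanoyl-2,4,6-trimethoxyphenyl)methyl]-3,5-dimethoxy-2-(trimethylsilyl)phenyl trifluoromethanesulfonate | C[Si](C)(C)c1c(OS(=O)(=O)C(F)(F)F)c(Cc2c(OC)cc(OC)c(C(=O)CCC)c2OC)c(OC)c(Cc2c(OC)cc(OC)c(C(=O)CCC)c2OC)c1OC
A2 | alternative 1 | butanoic acid | CCCC(=O)O
A3 | alternative 1 | 1-{3,5-bis[(3-butanoyl-2,4,6-trimethoxyphenyl)methyl]-2-hydroxy-4,6-dimethoxyphenyl}butan-1-one | CCCC(=O)c1c(O)c(Cc2c(OC)cc(OC)c(C(=O)CCC)c2OC)c(OC)c(Cc2c(OC)cc(OC)c(C(=O)CCC)c2OC)c1OC
A4 | alternative 2 | B–C–D nonamethyl ether in which the remaining carbon of each of rings B and D carries a CH2 bonded to C4 of a methyl 2,2-dimethyl-3,5,7-trioxodecanoate chain (two CH centres, unassigned) | CCCC(=O)c1c(OC)c(Cc2c(OC)c(CC(C(=O)CC(=O)CCC)C(=O)C(C)(C)C(=O)OC)c(OC)c(C(=O)CCC)c2OC)c(OC)c(Cc2c(OC)c(CC(C(=O)CC(=O)CCC)C(=O)C(C)(C)C(=O)OC)c(OC)c(C(=O)CCC)c2OC)c1OC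
A5 | alternative 2 | nonamethyl ether of the target (rings A and E closed, nine phenolic hydroxyls as methyl ethers) | CCCC(=O)c1c(OC)c(Cc2c(OC)c(CC3=C(O)C(C)(C)C(O)=C(C(=O)CCC)C3=O)c(OC)c(C(=O)CCC)c2OC)c(OC)c(Cc2c(OC)c(CC3=C(O)C(C)(C)C(O)=C(C(=O)CCC)C3=O)c(OC)c(C(=O)CCC)c2OC)c1OC
A6 | alternative 3 | 1-(2,4,6-trimethoxy-3,5-bis{2-[bis(trimethylsilyloxy)methylidene]-3-(trimethylsilyloxy)but-3-en-1-yl}phenyl)butan-1-one | CCCC(=O)c1c(OC)c(CC(C(=C)O[Si](C)(C)C)=C(O[Si](C)(C)C)O[Si](C)(C)C)c(OC)c(CC(C(=C)O[Si](C)(C)C)=C(O[Si](C)(C)C)O[Si](C)(C)C)c1OC
A7 | alternative 3 | 1-ethoxyhex-1-yn-3-one | CCCC(=O)C#COCC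
A8 | alternative 3 | 1-{3,5-bis[(3-butanoyl-4-ethoxy-2,6-dihydroxyphenyl)methyl]-2,4,6-trimethoxyphenyl}butan-1-one | CCCC(=O)c1c(OC)c(Cc2c(O)cc(OCC)c(C(=O)CCC)c2O)c(OC)c(Cc2c(O)cc(OCC)c(C(=O)CCC)c2O)c1OC
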